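Remark: carbons carry germacrane numbers (C1 furanone carbonyl, C2=C3 furanone olefin, C4=C5 Z olefin with C15 methyl, C6–C8 the three contiguous stereocentres, C9 methylene, C10 quaternary with C14 methyl, C11–C13 the methylene lactone unit). The C8 acyl group is read from the structure as the E isomer of 2-(acetoxymethyl)but-2-enoate (methyl trans to the carboxyl).

## The problem

The target is a ten-membered carbocycle (ring B, C1–C10) bridged by an oxygen between C3 and C10, so that C1, C2, C3, C10 and that oxygen form a 3(2H)-furanone (ring A). Ring B is fused at C6–C7 to an α-methylene-γ-butyrolactone (ring C, O6–C12 with C11=C13). The furanone is cross-conjugated with the Z C4=C5 olefin, and O8 carries an (E)-2-(acetoxymethyl)but-2-enoate. There are four stereocentres: the contiguous C6 (S), C7 (S) and C8 (R), and the remote quaternary C10 (R) that bears the bridging oxygen. C7 can direct C6 because the two are adjacent, and C7 and C8 can be set together in one allylation. C10 is quaternary and one methylene away from C8, so it cannot be trusted to control C8 and is best taken from the chiral pool. The fragile groups are the methylene lactone and the side-chain acrylate (Michael acceptors), the allylic acetate, and the furanone as a vinylogous ester that hydroxide can open. Two further hazards are the C10–O bond, which is β to any carbonyl placed at C8, and the 6,12-lactone, which can migrate to O8 under base. Ring B is a strained medium ring and must be closed irreversibly at a site where the open chain is already bent. That site exists: C6 is an allylic carbinol flanked by the Z C4=C5 olefin and by C7, so a Z-vinyl iodide at C5 and an aldehyde at C6 map directly onto ring B, and the hydroxyl created there lies γ to C12, ready to close ring C.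

## Retrosynthesis

**C8 ester (O8–acyl bond).** Target 36 is cut at the ester to the 8-hydroxy lactone 28 and the side-chain acid 34. The acid holds an allylic acetate and an acrylate that would not survive organometallic or fluoride steps, so it is put on last. The forward step only needs an acylation mild enough for the methylene lactone.

**Ring C (O6–C12 bond) and the O8 silyl group.** Alcohol 28 comes from its silyl ether 27, and 27 from the ring B hydroxy ester 26 by lactonisation. Keeping O8 silylated while ring C closes excludes the competing 8,12-lactone. The forward reactions are an acid-catalysed transesterification and a fluoride cleavage.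

**Ring B (C5–C6 bond), the key cut.** Hydroxy ester 26 is opened between C5 and C6 to the aldehyde vinyl iodide 24. This cut is preferred to C7–C8 or to an olefin-forming closure at C4=C5 for three reasons: it makes the ring and a stereocentre in one irreversible step, the Z geometry is fixed beforehand in the iodide, and the aldehyde is attacked by a non-basic vinylchromium. Precursor 24 is an open chain with one ring (A). The forward reaction must add to the aldehyde face that gives 6S and must not epimerise C7.

**C6 aldehyde and C12 ester from a lactone.** Aldehyde 24 comes from the primary alcohol 23, and 23 from the α-methylene lactone 21 by opening the O6–C12 bond (saponification and O-methylation). Lactone 21 is the silyl ether of 20. The detour through a lactone is accepted because only the ring holds C6 cis to the carbonyl in the allyl reagent, and that geometry is what yields the required 7,8-anti relationship. An open-chain 2-(bromomethyl)alk-2-enoate of the usual geometry would pass through the same chair to the syn isomer.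

**C7–C8 bond.** Adduct 20 is cut to aldehyde 15 and bromolactone 18 (Barbier allylation). Both C7 and C8 arise here, their relative configuration from the cyclic transition state. The step is intermolecular and early, so the two anti diastereomers that differ in their relation to C10 can be separated before material is committed. Bromolactone 18 comes in one operation from commercial 16. The face selectivity at C8 is the soft spot of the plan.

**Ring A (O–C3 bond) and C1–C2.** Aldehyde 15 is reached from alcohol 14 and silyl ether 13. Furanone 13 is opened at O–C3 to the hydroxy ynone 12, which is cut at C1–C2 into the lithium acetylide of iodoenyne 5 and Weinreb amide 10. A 5-endo cycloisomerisation of an α′-hydroxy ynone is a catalytic, neutral furanone synthesis, and the acylation of an acetylide by a Weinreb amide stops at the ketone.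

**C10 from the chiral pool.** Amide 10 comes from (R)-citramalic acid 6 through 7, 8 and 9: the α-hydroxy acid is tied up as a dioxolanone, the other carboxyl is reduced to the future C8 alcohol and silylated, and the dioxolanone is opened by the Weinreb amine. C10 is never a reacting centre, so its configuration is bought and not made.

**Z-iodoenyne.** Enyne 5 comes from enal 4, alcohol 3 and propargyl alcohol 1. The anti-carbomagnesiation of 1 fixes iodine cis to the carbinol carbon (the future C3) by mechanism. A Wittig-type iodo-olefination of an alkynyl methyl ketone would leave that geometry to chance.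

**Side chain.** Acid 34 comes from tert-butyl ester 33, the 1,3-transposed isomer of acetate 32, made from the Morita–Baylis–Hillman adduct 31 of tert-butyl acrylate 29 and acetaldehyde 30. The transposition gives the E olefin thermodynamically, and the tert-butyl ester is removed without touching the acetate.

## Roads not taken

**Alternative 1:** Ring A and C10 would be made together by cutting O–C3 and C9–C10. The alkynyl ketol A1 (acetyl, alkynyl and acetal-bearing methylene on one carbinol carbon) is treated with PtCl2 or AuCl3. The acetyl oxygen adds to C3 of the activated alkyne and C9 migrates from the carbinol carbon C1 to C10, giving furanone A2 with the quaternary centre, the Z C4=C5 olefin and a C8 acetal handle. Its merit is a single catalytic step that builds ring A and C10 with full atom economy, which is more elegant than the two-step Weinreb/ynone sequence used here. Its weak points for this target: the configuration of C10 depends on an enantiopure tertiary ketol A1 (S at C1 if the shift is suprafacial), whose synthesis by alkynylation of an unsymmetrical 1,2-diketone is itself an unsolved regio- and enantioselectivity problem; the conjugated enyne may open other cycloisomerisation channels; and A2 leaves ring B and C6–C8 untouched. The chosen plan sets against the elegance a C10 taken from citramalic acid with no stereochemical question, and a ring B closure that Alternative 1 does not provide.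

**Alternative 2:** Ring C would be built on a preformed ring B by cutting C7–C11 and C8–O. Bromoacetal A3, a ten-membered triene with a Z C7=C8 olefin, is treated with Bu3SnH under air. The C11 radical adds 5-exo to C7 and the C8 radical is trapped by oxygen, giving hydroxy acetal A4 (Ueno–Stork cyclisation with oxygenation). Its merits are that C6 would control both C7 and C8 in one step and that no polar organometallic meets the sensitive groups; in that respect it is better than the chosen plan, which needs a separation for C8. Its weak points are decisive. The triene A3 with its C6 centre must first be made by some other ring B closure, so the hardest problem is only postponed. The fusion (6,7-cis or trans) and the C8 configuration depend on the conformation of the macrocycle, not on the reaction. Tin radicals and oxygen are poorly matched with the cross-conjugated dienone. A4 lacks C13 and is at the acetal level, so oxidation and α-methylenation next to an oxygenated C8 would add about three steps with elimination risk. The chosen plan brings C11–C13 at the correct oxidation level from the allylation onward.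

**Alternative 3:** Ring B would be closed at C7–C8. Aldehyde A5, a 5-alkenyl-3-(bromomethyl)butenolide tethered to the furanone, is treated with indium metal. The allylindium adds through C7 to the C8 aldehyde and gives A6, which is identical with 28 of the chosen route. This road is shorter than the chosen one by roughly four steps: no lactone opening and reclosure and no silyl ether at O8. It also sets C7 and C8 under control of an existing C6 centre and within the ring, which may answer the C8/C10 question better than an intermolecular reaction can. Against it stand the need for an early, enantioselective C6 centre in A5 that is γ to the butenolide carbonyl and doubly allylic, so it is prone to vinylogous enolisation and racemisation through every later step, and a ten-membered closure that must tolerate a β-oxy aldehyde at high dilution. The chosen plan pays with more steps. In return it creates C6 last and together with the ring, makes the C7/C8 pair from two simple pieces at a stage where isomers can be separated, and closes ring B at an sp2 carbon with no allylic ambiguity.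

Key step: step 17

## Route

Step 1
Reactants: 1 prop-2-yn-1-ol (propargyl alcohol)
Product: 3 (Z)-3-iodo-2-methylprop-2-en-1-ol, via vinylmagnesium alkoxide 2 (not isolated)
Conditions: MeMgBr (2.5 equiv), CuI (10 mol %), Et2O, −10 °C → rt; then I2, THF, −10 °C
Reagents that add atoms: methylmagnesium bromide, C[Mg]Br; iodine, II
Why: Copper-catalysed anti-carbomagnesiation of the propargylic alkoxide places methyl on C4 and magnesium on C5 within a five-membered chelate, and iodinolysis with retention fixes iodine cis to the carbinol carbon (the future C3), which is the Z geometry of C4=C5.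

Step 2
Reactants: 3 (Z)-3-iodo-2-methylprop-2-en-1-ol
Product: 4 (Z)-3-iodo-2-methylprop-2-enal
Conditions: activated MnO2, CH2Cl2, rt, dark
Reagents that add atoms: none
Why: MnO2 oxidises allylic alcohols selectively under neutral conditions; the Z enal is labile to light and acid and is carried on as a filtered solution.

Step 3
Reactants: 4 (Z)-3-iodo-2-methylprop-2-enal
Product: 5 (Z)-1-iodo-2-methylbut-1-en-3-yne
Conditions: Me3SiCHN2, LiN(iPr)2, THF, −78 °C; then 4, −78 → 0 °C
Reagents that add atoms: trimethylsilyldiazomethane, C[Si](C)(C)C=[N+]=[N-]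
Why: Colvin homologation: the lithiated diazo compound adds 1,2 to the aldehyde in the cold, Peterson-type loss of lithium trimethylsilanolate gives a diazoalkene, and the alkylidene carbene rearranges by 1,2-hydride shift to the terminal alkyne. No alkoxide nucleophile is present that could add and eliminate at the β-iodo enal, and the olefin is not touched.

Step 4
Reactants: 6 (R)-citramalic acid
Product: 7 2-[(4R)-2,2,4-trimethyl-5-oxo-1,3-dioxolan-4-yl]acetic acid
Conditions: 2,2-dimethoxypropane, TsOH·H2O (cat.), CH2Cl2, rt
Reagents that add atoms: 2,2-dimethoxypropane, COC(C)(C)OC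
Why: Acid-catalysed acetalisation engages the α-hydroxy acid as a five-membered dioxolanone and leaves the β-carboxyl free, which tells the two carboxyl groups apart without touching C10.

Step 5
Reactants: 7 2-[(4R)-2,2,4-trimethyl-5-oxo-1,3-dioxolan-4-yl]acetic acid
Product: 8 (5R)-5-(2-hydroxyethyl)-2,2,5-trimethyl-1,3-dioxolan-4-one
Conditions: BH3·SMe2, THF, 0 °C → rt; MeOH quench
Reagents that add atoms: none
Why: Borane reduces a free carboxylic acid much faster than the dioxolanone carbonyl, as established for the malic acid analogue; the alcohol is silylated at once because acid would rearrange it to a hydroxy butyrolactone.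

Step 6
Reactants: 8 (5R)-5-(2-hydroxyethyl)-2,2,5-trimethyl-1,3-dioxolan-4-one
Product: 9 (5R)-5-[2-(tert-butyldimethylsilyloxy)ethyl]-2,2,5-trimethyl-1,3-dioxolan-4-one
Conditions: TBSCl, imidazole, CH2Cl2, 0 °C → rt
Reagents that add atoms: tert-butyldimethylsilyl chloride, CC(C)(C)[Si](C)(C)Cl
Why: Standard silylation of a primary alcohol; the silyl ether carries O8 through the organolithium and gold steps.

Step 7
Reactants: 9 (5R)-5-[2-(tert-butyldimethylsilyloxy)ethyl]-2,2,5-trimethyl-1,3-dioxolan-4-one
Product: 10 (2R)-4-(tert-butyldimethylsilyloxy)-2-hydroxy-N-methoxy-N,2-dimethylbutanamide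
Conditions: MeNH(OMe)·HCl, iPrMgCl, THF, −20 °C; then 9, −20 → 0 °C
Reagents that add atoms: N,O-dimethylhydroxylamine hydrochloride, CNOC.Cl
Why: The dioxolanone is an activated ester; the preformed chloromagnesium amide attacks its carbonyl and acetone is lost, giving the α-hydroxy Weinreb amide directly (aminolysis of an acetonide-protected α-hydroxy acid).

Step 8
Reactants: 5 (Z)-1-iodo-2-methylbut-1-en-3-yne; 10 (2R)-4-(tert-butyldimethylsilyloxy)-2-hydroxy-N-methoxy-N,2-dimethylbutanamide
Product: 12 (3R,7Z)-1-(tert-butyldimethylsilyloxy)-3-hydroxy-8-iodo-3,7-dimethyloct-7-en-5-yn-4-one, via lithium acetylide 11 (not isolated)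
Conditions: 5 (2.5 equiv), LiN(SiMe3)2 (2.4 equiv), THF, −78 °C; then 10, −78 → −30 °C; aq. NH4Cl
Reagents that add atoms: none
Why: The silylamide deprotonates the alkyne without the halogen–lithium exchange an alkyllithium would cause; one equivalent of acetylide is spent on the tertiary hydroxyl and the next adds to the Weinreb amide. The chelated tetrahedral intermediate releases the ynone only on quench, so no over-addition occurs.

Step 9
Reactants: 12 (3R,7Z)-1-(tert-butyldimethylsilyloxy)-3-hydroxy-8-iodo-3,7-dimethyloct-7-en-5-yn-4-one
Product: 13 (2R)-2-[2-(tert-butyldimethylsilyloxy)ethyl]-5-[(Z)-1-iodoprop-1-en-2-yl]-2-methylfuran-3(2H)-one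
Conditions: Ph3PAuNTf2 (5 mol %), toluene, rt
Reagents that add atoms: none
Why: Cationic monovalent gold activates the ynone triple bond, the tertiary hydroxyl adds 5-endo-dig to C3 and protodeauration gives the 3(2H)-furanone (ring A), a known cycloisomerisation of α′-hydroxy ynones. The vinyl iodide is inert because monovalent gold does not insert into the C–I bond under these conditions.

Step 10
Reactants: 13 (2R)-2-[2-(tert-butyldimethylsilyloxy)ethyl]-5-[(Z)-1-iodoprop-1-en-2-yl]-2-methylfuran-3(2H)-one
Product: 14 (2R)-2-(2-hydroxyethyl)-5-[(Z)-1-iodoprop-1-en-2-yl]-2-methylfuran-3(2H)-one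
Conditions: HF·pyridine, THF, 0 °C → rt
Reagents that add atoms: none
Why: Fluoride cleavage of a primary silyl ether under buffered acidic conditions, to which the vinylogous ester and the vinyl iodide are inert.

Step 11
Reactants: 14 (2R)-2-(2-hydroxyethyl)-5-[(Z)-1-iodoprop-1-en-2-yl]-2-methylfuran-3(2H)-one
Product: 15 2-{(2R)-5-[(Z)-1-iodoprop-1-en-2-yl]-2-methyl-3-oxo-2,3-dihydrofuran-2-yl}acetaldehyde
Conditions: Dess–Martin periodinane, NaHCO3, CH2Cl2, 0 °C → rt
Reagents that add atoms: none
Why: Dess–Martin oxidation is non-basic, so the aldehyde forms without β-elimination of the C10 oxygen (a vinylogous carboxylate leaving group); the aldehyde is used crude.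

Step 12
Reactants: 16 3-methylenedihydrofuran-2(3H)-one (α-methylene-γ-butyrolactone)
Product: 18 3-(bromomethyl)furan-2(5H)-one, via dibromolactone 17 (not isolated)
Conditions: Br2, CH2Cl2, 0 °C; then Et3N (1.05 equiv), 0 °C → rt
Reagents that add atoms: bromine, BrBr
Why: Bromine adds to the exocyclic olefin and triethylamine removes HBr from the tertiary α-bromide across a ring C–H (E2), the classical bromination–dehydrobromination route to butenolides. The endocyclic conjugated olefin results and the primary bromide becomes allylic.

Step 13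
Reactants: 15 2-{(2R)-5-[(Z)-1-iodoprop-1-en-2-yl]-2-methyl-3-oxo-2,3-dihydrofuran-2-yl}acetaldehyde; 18 3-(bromomethyl)furan-2(5H)-one
Product: 20 (4R)-4-[(1R)-1-hydroxy-2-{(2R)-5-[(Z)-1-iodoprop-1-en-2-yl]-2-methyl-3-oxo-2,3-dihydrofuran-2-yl}ethyl]-3-methylenedihydrofuran-2(3H)-one, via allylindium dibromide 19 (not isolated)
Conditions: In powder, THF/H2O (1:1), rt
Reagents that add atoms: none
Why: Barbier allylation: indium inserts into the allylic bromide and the allylindium adds through its γ-carbon (C7) in a Zimmerman–Traxler chair. The lactone ring holds C6 cis to the carbonyl (E-crotyl-type geometry), so C6 and the aldehyde residue are both equatorial and the 7,8-anti adduct forms, as is known for this bromolactone. Quaternary C10 gives only weak 1,3-control of the aldehyde face, so 20 (7R,8R) is expected together with its 7S,8S anti companion and is to be separated by chromatography here.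

Step 14
Reactants: 20 (4R)-4-[(1R)-1-hydroxy-2-{(2R)-5-[(Z)-1-iodoprop-1-en-2-yl]-2-methyl-3-oxo-2,3-dihydrofuran-2-yl}ethyl]-3-methylenedihydrofuran-2(3H)-one
Product: 21 (4R)-4-[(1R)-1-(tert-butyldimethylsilyloxy)-2-{(2R)-5-[(Z)-1-iodoprop-1-en-2-yl]-2-methyl-3-oxo-2,3-dihydrofuran-2-yl}ethyl]-3-methylenedihydrofuran-2(3H)-one
Conditions: TBSOTf, 2,6-lutidine, CH2Cl2, −78 → 0 °C
Reagents that add atoms: tert-butyldimethylsilyl triflate, CC(C)(C)[Si](C)(C)OS(=O)(=O)C(F)(F)F
Why: A silyl triflate with a hindered pyridine base silylates the secondary alcohol fast in the cold, before translactonisation to the 8,12-lactone can set in.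

Step 15
Reactants: 21 (4R)-4-[(1R)-1-(tert-butyldimethylsilyloxy)-2-{(2R)-5-[(Z)-1-iodoprop-1-en-2-yl]-2-methyl-3-oxo-2,3-dihydrofuran-2-yl}ethyl]-3-methylenedihydrofuran-2(3H)-one
Product: 23 methyl (3R,4R)-4-(tert-butyldimethylsilyloxy)-3-(hydroxymethyl)-5-{(2R)-5-[(Z)-1-iodoprop-1-en-2-yl]-2-methyl-3-oxo-2,3-dihydrofuran-2-yl}-2-methylenepentanoate, via potassium carboxylate 22 (not isolated)
Conditions: KOH (1.2 equiv), THF/H2O, 0 °C; concentrate; MeI, DMF, 0 °C → rt
Reagents that add atoms: potassium hydroxide, [K+].[OH-]; iodomethane, CI
Why: Saponification of the γ-lactone with about one equivalent of hydroxide in the cold, then O-alkylation of the carboxylate salt in a dipolar aprotic solvent, gives the open γ-hydroxy ester without passing through the free hydroxy acid, which would relactonise. Acyl–oxygen cleavage leaves C7 and C8 untouched.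

Step 16
Reactants: 23 methyl (3R,4R)-4-(tert-butyldimethylsilyloxy)-3-(hydroxymethyl)-5-{(2R)-5-[(Z)-1-iodoprop-1-en-2-yl]-2-methyl-3-oxo-2,3-dihydrofuran-2-yl}-2-methylenepentanoate
Product: 24 methyl (3S,4R)-4-(tert-butyldimethylsilyloxy)-3-formyl-5-{(2R)-5-[(Z)-1-iodoprop-1-en-2-yl]-2-methyl-3-oxo-2,3-dihydrofuran-2-yl}-2-methylenepentanoate
Conditions: Dess–Martin periodinane, NaHCO3, CH2Cl2, 0 °C
Reagents that add atoms: none
Why: Buffered Dess–Martin oxidation of the primary alcohol; the α-branched, β,γ-unsaturated aldehyde can epimerise at C7 or shift its double bond, so it is filtered and used at once.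

Step 17
Reactants: 24 methyl (3S,4R)-4-(tert-butyldimethylsilyloxy)-3-formyl-5-{(2R)-5-[(Z)-1-iodoprop-1-en-2-yl]-2-methyl-3-oxo-2,3-dihydrofuran-2-yl}-2-methylenepentanoate
Product: 26 methyl 2-[(4Z,6S,7R,8R,10R)-8-(tert-butyldimethylsilyloxy)-6-hydroxy-4,10-dimethyl-1-oxo-3,10-epoxycyclodeca-2,4-dien-7-yl]prop-2-enoate (ring B hydroxy ester), via vinylchromium dichloride 25 (not isolated)
Conditions: CrCl2 (10 equiv), NiCl2 (0.1 equiv), degassed DMSO, rt, slow addition of 24 to about 3 mM; aq. NH4Cl
Reagents that add atoms: none
Why: Nozaki–Hiyama–Kishi reaction: CrCl2 reduces NiCl2 to zerovalent nickel, which inserts into the C5–I bond with retention of the Z geometry, the vinyl group passes to trivalent chromium (25), and the vinylchromium adds to the C6 aldehyde through a chromium-bound carbonyl. The closest known reaction type is the nickel/chromium-mediated macrocyclisation of vinyl iodides onto aldehydes used for medium and large carbocycles. Ring B closes by a 10-exo-trig addition that forms C5–C6, with ring A acting as a rigid turn. The new C6 centre is controlled by C7: in the Felkin–Anh arrangement the ring bond C7–C8 lies anti to the incoming C5, the acrylate branch sits next to the carbonyl oxygen and the vinyl group passes the small C7–H, which gives the 6S alcohol (6,7-trans after lactonisation). The step needs chemoselectivity for the aldehyde over the methyl ester, the acrylate and the furanone carbonyl, and this is inherent in vinylchromium reagents, which are neither basic nor good Michael donors, so C7 is not epimerised and the silyl ether is not eliminated. Ring closure is favoured over oligomerisation by slow addition at millimolar concentration and by the Z olefin, which together with the furanone holds C5 within reach of C6.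

Step 18
Reactants: 26 methyl 2-[(4Z,6S,7R,8R,10R)-8-(tert-butyldimethylsilyloxy)-6-hydroxy-4,10-dimethyl-1-oxo-3,10-epoxycyclodeca-2,4-dien-7-yl]prop-2-enoate
Product: 27 (4Z,6S,7R,8R,10R)-8-(tert-butyldimethylsilyloxy)-3,10-epoxy-1-oxogermacra-2,4,11(13)-trien-12,6-olide
Conditions: camphorsulfonic acid (cat.), CH2Cl2, rt
Reagents that add atoms: none
Why: Acid-catalysed lactonisation of a γ-hydroxy ester closes ring C; only the 6,12-lactone can form because O8 is silylated.

Step 19
Reactants: 27 (4Z,6S,7R,8R,10R)-8-(tert-butyldimethylsilyloxy)-3,10-epoxy-1-oxogermacra-2,4,11(13)-trien-12,6-olide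
Product: 28 (4Z,6S,7S,8R,10R)-8-hydroxy-3,10-epoxy-1-oxogermacra-2,4,11(13)-trien-12,6-olide
Conditions: HF·pyridine, THF, 0 °C → rt
Reagents that add atoms: none
Why: Fluoride cleavage of the secondary silyl ether under buffered acidic conditions, which avoid the alkoxide that could translactonise to the 8,12-olide or add to the methylene lactone.

Step 20
Reactants: 29 tert-butyl acrylate; 30 acetaldehyde
Product: 31 tert-butyl 3-hydroxy-2-methylenebutanoate (racemic)
Conditions: DABCO (cat.), 1,4-dioxane/H2O, rt
Reagents that add atoms: none
Why: Morita–Baylis–Hillman reaction of an acrylate with an aliphatic aldehyde; the carbinol centre is lost again in step 22, so its configuration is irrelevant.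

Step 21
Reactants: 31 tert-butyl 3-hydroxy-2-methylenebutanoate
Product: 32 tert-butyl 3-acetoxy-2-methylenebutanoate (racemic)
Conditions: Ac2O, Et3N, DMAP (cat.), CH2Cl2, 0 °C → rt
Reagents that add atoms: acetic anhydride, CC(=O)OC(C)=O
Why: Routine acetylation of a secondary allylic alcohol.

Step 22
Reactants: 32 tert-butyl 3-acetoxy-2-methylenebutanoate
Product: 33 tert-butyl (E)-2-(acetoxymethyl)but-2-enoate
Conditions: DABCO (20 mol %), THF, reflux
Reagents that add atoms: none
Why: Amine-catalysed 1,3-transposition of a Morita–Baylis–Hillman acetate (SN2′ addition of DABCO, then SN2′ return of acetate) gives the thermodynamically preferred trisubstituted olefin with the methyl group trans to the ester, the E isomer needed in the side chain.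

Step 23
Reactants: 33 tert-butyl (E)-2-(acetoxymethyl)but-2-enoate
Product: 34 (E)-2-(acetoxymethyl)but-2-enoic acid
Conditions: CF3CO2H, CH2Cl2, 0 °C → rt
Reagents that add atoms: none
Why: Acidolysis of the tert-butyl ester through the tert-butyl cation leaves the primary allylic acetate and the olefin geometry untouched.

Step 24
Reactants: 28 (4Z,6S,7S,8R,10R)-8-hydroxy-3,10-epoxy-1-oxogermacra-2,4,11(13)-trien-12,6-olide; 34 (E)-2-(acetoxymethyl)but-2-enoic acid
Product: 36 CNP0176571.1, the 8-O-[(E)-2-(acetoxymethyl)but-2-enoyl] ester of 28, via mixed anhydride 35 (not isolated)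
Conditions: 34, 2,4,6-trichlorobenzoyl chloride, Et3N, toluene, rt; then 28, DMAP (0.2 equiv), rt
Reagents that add atoms: none
Why: Yamaguchi esterification: the mixed anhydride acylates the secondary C8 hydroxyl at the less hindered carbonyl. DMAP is kept substoichiometric to limit its SN2′ attack on the allylic acetate, and no stereocentre is involved.

## Compound list

1 | prop-2-yn-1-ol | C#CCO | starting material
2 | bromomagnesium (Z)-3-(bromomagnesio)-2-methylprop-2-en-1-olate | Br[Mg]OC/C(C)=C\[Mg]Br | intermediate
3 | (Z)-3-iodo-2-methylprop-2-en-1-ol | OC/C(C)=C\I | intermediate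
4 | (Z)-3-iodo-2-methylprop-2-enal | O=C/C(C)=C\I | intermediate
5 | (Z)-1-iodo-2-methylbut-1-en-3-yne | C#C/C(C)=C\I | intermediate
6 | (R)-citramalic acid | C[C@@](O)(CC(=O)O)C(=O)O | starting material
7 | 2-[(4R)-2,2,4-trimethyl-5-oxo-1,3-dioxolan-4-yl]acetic acid | C[C@]1(CC(=O)O)OC(C)(C)OC1=O | intermediate
8 | (5R)-5-(2-hydroxyethyl)-2,2,5-trimethyl-1,3-dioxolan-4-one | C[C@]1(CCO)OC(C)(C)OC1=O | intermediate
9 | (5R)-5-[2-(tert-butyldimethylsilyloxy)ethyl]-2,2,5-trimethyl-1,3-dioxolan-4-one | C[C@]1(CCO[Si](C)(C)C(C)(C)C)OC(C)(C)OC1=O | intermediate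
10 | (2R)-4-(tert-butyldimethylsilyloxy)-2-hydroxy-N-methoxy-N,2-dimethylbutanamide | CON(C)C(=O)[C@](C)(O)CCO[Si](C)(C)C(C)(C)C | intermediate
11 | lithium (Z)-4-iodo-3-methylbut-3-en-1-yn-1-ide | [Li]C#C/C(C)=C\I | intermediate
12 | (3R,7Z)-1-(tert-butyldimethylsilyloxy)-3-hydroxy-8-iodo-3,7-dimethyloct-7-en-5-yn-4-one | C[C@@](O)(CCO[Si](C)(C)C(C)(C)C)C(=O)C#C/C(C)=C\I | intermediate
13 | (2R)-2-[2-(tert-butyldimethylsilyloxy)ethyl]-5-[(Z)-1-iodoprop-1-en-2-yl]-2-methylfuran-3(2H)-one | C[C@]1(CCO[Si](C)(C)C(C)(C)C)OC(/C(C)=C\I)=CC1=O | intermediate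
14 | (2R)-2-(2-hydroxyethyl)-5-[(Z)-1-iodoprop-1-en-2-yl]-2-methylfuran-3(2H)-one | C[C@]1(CCO)OC(/C(C)=C\I)=CC1=O | intermediate
15 | 2-{(2R)-5-[(Z)-1-iodoprop-1-en-2-yl]-2-methyl-3-oxo-2,3-dihydrofuran-2-yl}acetaldehyde | C[C@]1(CC=O)OC(/C(C)=C\I)=CC1=O | intermediate
16 | 3-methylenedihydrofuran-2(3H)-one | C=C1CCOC1=O | starting material
17 | 3-bromo-3-(bromomethyl)dihydrofuran-2(3H)-one (racemic) | BrCC1(Br)CCOC1=O | intermediate
18 | 3-(bromomethyl)furan-2(5H)-one | BrCC1=CCOC1=O | intermediate
19 | [(2-oxo-2,5-dihydrofuran-3-yl)methyl]indium dibromide | Br[In](Br)CC1=CCOC1=O | intermediate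
20 | (4R)-4-[(1R)-1-hydroxy-2-{(2R)-5-[(Z)-1-iodoprop-1-en-2-yl]-2-methyl-3-oxo-2,3-dihydrofuran-2-yl}ethyl]-3-methylenedihydrofuran-2(3H)-one | C=C1C(=O)OC[C@@H]1[C@H](O)C[C@@]2(C)OC(/C(C)=C\I)=CC2=O | intermediate
21 | (4R)-4-[(1R)-1-(tert-butyldimethylsilyloxy)-2-{(2R)-5-[(Z)-1-iodoprop-1-en-2-yl]-2-methyl-3-oxo-2,3-dihydrofuran-2-yl}ethyl]-3-methylenedihydrofuran-2(3H)-one | C=C1C(=O)OC[C@@H]1[C@H](O[Si](C)(C)C(C)(C)C)C[C@@]2(C)OC(/C(C)=C\I)=CC2=O | intermediate
22 | potassium (3R,4R)-4-(tert-butyldimethylsilyloxy)-3-(hydroxymethyl)-5-{(2R)-5-[(Z)-1-iodoprop-1-en-2-yl]-2-methyl-3-oxo-2,3-dihydrofuran-2-yl}-2-methylenepentanoate | C=C(C(=O)[O-])[C@H](CO)[C@H](O[Si](C)(C)C(C)(C)C)C[C@@]1(C)OC(/C(C)=C\I)=CC1=O.[K+] | intermediate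
23 | methyl (3R,4R)-4-(tert-butyldimethylsilyloxy)-3-(hydroxymethyl)-5-{(2R)-5-[(Z)-1-iodoprop-1-en-2-yl]-2-methyl-3-oxo-2,3-dihydrofuran-2-yl}-2-methylenepentanoate | C=C(C(=O)OC)[C@H](CO)[C@H](O[Si](C)(C)C(C)(C)C)C[C@@]1(C)OC(/C(C)=C\I)=CC1=O | intermediate
24 | methyl (3S,4R)-4-(tert-butyldimethylsilyloxy)-3-formyl-5-{(2R)-5-[(Z)-1-iodoprop-1-en-2-yl]-2-methyl-3-oxo-2,3-dihydrofuran-2-yl}-2-methylenepentanoate | C=C(C(=O)OC)[C@H](C=O)[C@H](O[Si](C)(C)C(C)(C)C)C[C@@]1(C)OC(/C(C)=C\I)=CC1=O | intermediate
25 | C5 dichlorochromium derivative of 24 (vinylchromium, chromium in place of iodine) | C=C(C(=O)OC)[C@H](C=O)[C@H](O[Si](C)(C)C(C)(C)C)C[C@@]1(C)OC(/C(C)=C\[Cr](Cl)Cl)=CC1=O | intermediate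
26 | methyl 2-[(4Z,6S,7R,8R,10R)-8-(tert-butyldimethylsilyloxy)-6-hydroxy-4,10-dimethyl-1-oxo-3,10-epoxycyclodeca-2,4-dien-7-yl]prop-2-enoate | COC(=O)C(=C)[C@@H]1[C@@H](O)/C=C(/C)C2=CC(=O)[C@@](C)(C[C@H]1O[Si](C)(C)C(C)(C)C)O2 | intermediate
27 | (4Z,6S,7R,8R,10R)-8-(tert-butyldimethylsilyloxy)-3,10-epoxy-1-oxogermacra-2,4,11(13)-trien-12,6-olide | C=C1C(=O)O[C@H]2/C=C(/C)C3=CC(=O)[C@@](C)(C[C@@H](O[Si](C)(C)C(C)(C)C)[C@H]12)O3 | intermediate
28 | (4Z,6S,7S,8R,10R)-8-hydroxy-3,10-epoxy-1-oxogermacra-2,4,11(13)-trien-12,6-olide | C=C1C(=O)O[C@H]2/C=C(/C)C3=CC(=O)[C@@](C)(C[C@@H](O)[C@H]12)O3 | intermediate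
29 | tert-butyl acrylate | C=CC(=O)OC(C)(C)C | starting material
30 | acetaldehyde | CC=O | starting material
31 | tert-butyl 3-hydroxy-2-methylenebutanoate (racemic) | C=C(C(C)O)C(=O)OC(C)(C)C | intermediate
32 | tert-butyl 3-acetoxy-2-methylenebutanoate (racemic) | C=C(C(C)OC(C)=O)C(=O)OC(C)(C)C | intermediate
33 | tert-butyl (E)-2-(acetoxymethyl)but-2-enoate | C/C=C(\COC(C)=O)C(=O)OC(C)(C)C | intermediate
34 | (E)-2-(acetoxymethyl)but-2-enoic acid | C/C=C(\COC(C)=O)C(=O)O | intermediate
35 | (E)-2-(acetoxymethyl)but-2-enoic 2,4,6-trichlorobenzoic anhydride | C/C=C(\COC(C)=O)C(=O)OC(=O)c1c(Cl)cc(Cl)cc1Cl | intermediate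
36 | CNP0176571.1, (4Z,6S,7S,8R,10R)-8-[(E)-2-(acetoxymethyl)but-2-enoyloxy]-3,10-epoxy-1-oxogermacra-2,4,11(13)-trien-12,6-olide | C=C1C(=O)O[C@H]2/C=C(/C)C3=CC(=O)[C@@](C)(C[C@@H](OC(=O)/C(=C/C)COC(C)=O)[C@H]12)O3 | target

## Step count and least certain steps

Total: 24 steps. Longest linear sequence: 16 steps, from 6 to 36 (steps 4–11, 13–19 and 24).

**Step 17 (key step).** The most likely failure is poor facial selectivity at C6 in the strained bicyclic transition state, with loss of the C7 configuration or double-bond migration in aldehyde 24 under the Lewis-acidic chromium medium as a second hazard. Fallback: it sets out from 24, and the ring is closed as before. If the 6R alcohol dominates, this C6 epimer, methyl 2-[(4Z,6R,7R,8R,10R)-8-(tert-butyldimethylsilyloxy)-6-hydroxy-4,10-dimethyl-1-oxo-3,10-epoxycyclodeca-2,4-dien-7-yl]prop-2-enoate F1, is hydrolysed with Me3SnOH in 1,2-dichloroethane to the corresponding seco acid F2. F2 is then lactonised under Mitsunobu conditions (PPh3, diisopropyl azodicarboxylate, THF, 0 °C), where the carboxylate displaces the activated C6 oxygen with inversion. The sequence comes back to the route at 27. C6 is then fixed by SN2 inversion during ring C formation instead of by the carbonyl addition.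

**Step 13.** The most likely failure is poor facial selectivity at the aldehyde (C8 relative to remote C10), since the chair fixes only the 7,8-anti relationship. Fallback: from 15 and 18 the allylation is run under catalyst control as a chromium-catalysed asymmetric Nozaki–Hiyama allylation (CrCl2 10 mol %, a chiral tridentate bis(oxazolinyl)carbazole ligand, Mn powder, Me3SiCl, THF). No nickel is present, so the vinyl iodide is not activated. The first product is the C8 trimethylsilyl ether of 20 F3, which dilute acid converts to 20, where the route is rejoined. The ligand enantiomer is chosen to deliver the 8R carbinol, and the E-crotyl-type geometry of the reagent again secures the anti relationship.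

**Step 15.** The most likely failure is relactonisation of the γ-hydroxy acid or ester during isolation, with competing attack of hydroxide on the furanone as a second risk. Fallback: from 21 the saponification and methylation are run as before, but the alcohol is not isolated. Et3SiCl and imidazole are added to the DMF solution to trap it as methyl (3R,4R)-4-(tert-butyldimethylsilyloxy)-3-[(triethylsilyloxy)methyl]-5-{(2R)-5-[(Z)-1-iodoprop-1-en-2-yl]-2-methyl-3-oxo-2,3-dihydrofuran-2-yl}-2-methylenepentanoate F4. Swern oxidation (oxalyl chloride, DMSO, then iPr2NEt, −78 °C) converts the primary triethylsilyl ether directly into the aldehyde and leaves the secondary silyl ether, so the route is rejoined at 24 without a free hydroxy ester.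

**Step 3.** The most likely failure is isomerisation of the Z olefin or addition–elimination at the β-iodo enal during homologation, together with loss of the volatile enyne. Fallback: it sets out from 10 and 4 and builds ring A by the classical diketone route. MeMgBr converts 10 into (3R)-5-(tert-butyldimethylsilyloxy)-3-hydroxy-3-methylpentan-2-one F5. Its dianion (LiN(iPr)2, 2.2 equiv) adds to 4 to give the aldol (3R,7Z)-1-(tert-butyldimethylsilyloxy)-3,6-dihydroxy-8-iodo-3,7-dimethyloct-7-en-4-one F6. Dess–Martin oxidation gives the hydroxy 1,3-diketone F7, and TsOH (cat.) in toluene cyclodehydrates it to the furanone. The route is rejoined at 13, and steps 3, 8 and 9 are bypassed.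

**Step 24.** The most likely failure is slow acylation of the hindered C8 hydroxyl, which would allow nucleophilic attack of DMAP on the allylic acetate of the activated acid or base-induced migration of the lactone to O8. Fallback: it sets out from 31 and 28. Concentrated HBr converts 31 into (Z)-2-(bromomethyl)but-2-enoic acid F8 (SN2′ bromination with loss of the tert-butyl group). Oxalyl chloride gives the acid chloride F9, which acylates 28 with pyridine and no nucleophilic catalyst to the 8-O-[(Z)-2-(bromomethyl)but-2-enoyl] ester of 28 F10. CsOAc in DMF displaces the primary allylic bromide, and the route is rejoined at 36.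

## Further compounds

F1 | step 17 | methyl 2-[(4Z,6R,7R,8R,10R)-8-(tert-butyldimethylsilyloxy)-6-hydroxy-4,10-dimethyl-1-oxo-3,10-epoxycyclodeca-2,4-dien-7-yl]prop-2-enoate | COC(=O)C(=C)[C@@H]1[C@H](O)/C=C(/C)C2=CC(=O)[C@@](C)(C[C@H]1O[Si](C)(C)C(C)(C)C)O2
F2 | step 17 | 2-[(4Z,6R,7R,8R,10R)-8-(tert-butyldimethylsilyloxy)-6-hydroxy-4,10-dimethyl-1-oxo-3,10-epoxycyclodeca-2,4-dien-7-yl]prop-2-enoic acid | OC(=O)C(=C)[C@@H]1[C@H](O)/C=C(/C)C2=CC(=O)[C@@](C)(C[C@H]1O[Si](C)(C)C(C)(C)C)O2
F3 | step 13 | C8 trimethylsilyl ether of 20 | C=C1C(=O)OC[C@@H]1[C@H](O[Si](C)(C)C)C[C@@]2(C)OC(/C(C)=C\I)=CC2=O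
F4 | step 15 | methyl (3R,4R)-4-(tert-butyldimethylsilyloxy)-3-[(triethylsilyloxy)methyl]-5-{(2R)-5-[(Z)-1-iodoprop-1-en-2-yl]-2-methyl-3-oxo-2,3-dihydrofuran-2-yl}-2-methylenepentanoate | C=C(C(=O)OC)[C@H](CO[Si](CC)(CC)CC)[C@H](O[Si](C)(C)C(C)(C)C)C[C@@]1(C)OC(/C(C)=C\I)=CC1=O
F5 | step 3 | (3R)-5-(tert-butyldimethylsilyloxy)-3-hydroxy-3-methylpentan-2-one | C[C@@](O)(CCO[Si](C)(C)C(C)(C)C)C(C)=O
F6 | step 3 | (3R,7Z)-1-(tert-butyldimethylsilyloxy)-3,6-dihydroxy-8-iodo-3,7-dimethyloct-7-en-4-one (mixture at C6 of the chain) | C[C@@](O)(CCO[Si](C)(C)C(C)(C)C)C(=O)CC(O)/C(C)=C\I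
F7 | step 3 | (3R,7Z)-1-(tert-butyldimethylsilyloxy)-3-hydroxy-8-iodo-3,7-dimethyloct-7-ene-4,6-dione | C[C@@](O)(CCO[Si](C)(C)C(C)(C)C)C(=O)CC(=O)/C(C)=C\I
F8 | step 24 | (Z)-2-(bromomethyl)but-2-enoic acid | C/C=C(\CBr)C(=O)O
F9 | step 24 | (Z)-2-(bromomethyl)but-2-enoyl chloride | C/C=C(\CBr)C(Cl)=O
F10 | step 24 | 8-O-[(Z)-2-(bromomethyl)but-2-enoyl] ester of 28 | C=C1C(=O)O[C@H]2/C=C(/C)C3=CC(=O)[C@@](C)(C[C@@H](OC(=O)/C(=C/C)CBr)[C@H]12)O3
A1 | alternative 1 | (3S,6Z)-3-[(1,3-dioxolan-2-yl)methyl]-8-(tert-butyldimethylsilyloxy)-3-hydroxy-6-methyloct-6-en-4-yn-2-one | CC(=O)[C@](O)(CC1OCCO1)C#C/C(C)=C\CO[Si](C)(C)C(C)(C)C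
A2 | alternative 1 | (2R)-2-[(1,3-dioxolan-2-yl)methyl]-5-[(Z)-4-(tert-butyldimethylsilyloxy)but-2-en-2-yl]-2-methylfuran-3(2H)-one | C[C@]1(CC2OCCO2)OC(/C(C)=C\CO[Si](C)(C)C(C)(C)C)=CC1=O
A3 | alternative 2 | 6-O-(2-bromo-1-ethoxyethyl) ether of the ring A/B triene with Z C4=C5 and Z C7=C8 olefins | CCOC(CBr)O[C@H]1/C=C(/C)C2=CC(=O)[C@@](C)(C/C=C\1)O2
A4 | alternative 2 | 8-hydroxy lactol ethyl acetal with rings A, B and C | C1[C@@H](OCC)O[C@H]2/C=C(/C)C3=CC(=O)[C@@](C)(C[C@@H](O)[C@H]12)O3
A5 | alternative 3 | 2-{(2R)-5-[(Z)-1-((2S)-4-(bromomethyl)-5-oxo-2,5-dihydrofuran-2-yl)prop-1-en-2-yl]-2-methyl-3-oxo-2,3-dihydrofuran-2-yl}acetaldehyde | BrCC1=C[C@H](/C=C(/C)C2=CC(=O)[C@@](C)(CC=O)O2)OC1=O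
A6 | alternative 3 | 8-hydroxy furanone methylene lactone, identical with 28 | C=C1C(=O)O[C@H]2/C=C(/C)C3=CC(=O)[C@@](C)(C[C@@H](O)[C@H]12)O3
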